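**Remark on the chemistry (assumption).** The SMILES is read as an 8‑epi‑drimane, (5S,8S,9R,10S), with 5α‑H, 10β‑CH3, 9α‑H, 8α‑CH3 and an axial 8β‑OH, an (E)‑C11=C1′ bond with C9 syn to C2′, and (R)‑C5′. Atom labels: decalin C1–C10 (drimane numbering), C11 = the CH on C9, ring D = C1′ (ylidene carbon), C2′ (C–OH), C3′ (=CH), C4′ (C=O), C5′ (CHCl). The lactone carbonyl carbon of 1 becomes C1′.

## Analysis of the target

The target joins an 8‑epi‑drimane trans‑decalin (rings A/B, C1–C10; gem‑dimethyl at C4, angular methyl at C10, tertiary carbinol at C8) through the exocyclic trisubstituted alkene C11=C1′ to ring D, a 4‑alkylidene‑5‑chloro‑3‑hydroxycyclopent‑2‑enone that is the enol of a 1,3‑dione. The decalin carries four contiguous stereocentres; the axial 8β‑OH is syn‑diaxial to the C10 methyl and cis to the C9 side chain, which makes it the C8 epimer of the sclareol series. The fifth stereocentre, (R)‑C5′, bears chlorine, is α to the C4′ ketone and allylic, and lies four bonds from C9. C9 is flanked by two quaternary carbons whose methyl groups (8α and 10β) cover the two faces of ring D about equally, so the decalin cannot be expected to control C5′. The C11=C1′ bond has C9 on the side of C2′, so O8 and the C2′ oxygen sit on the same flank of the alkene, separated by a gap that one atom can bridge. Sensitive points are the vinylogous acid (acidic, tautomerisable, nucleophilic at C3′), the epimerisable C5′–Cl, the tertiary C8–O bond (ionises in acid) and the retro‑aldol relationship between O8 and any carbonyl at C11. The feature the route exploits is the constitution of ring D: C2′=C3′ is an alkyne, C4′=O is a carbonylation carbon, and C11=C1′–C5′ is an allene C11=C1′=C5′ of which only the distal double bond is consumed. A silicon atom between O8 and C2′ puts all of these in one molecule, and the resulting seven‑membered ring O8–C8–C9–C11=C1′–C2′–Si can hold C11=C1′ only in the geometry of the target. The difficulty is therefore not the decalin but the combination of ring‑D regiochemistry (C1′ is not the central carbon of the 1,3‑dione, so Knoevenagel logic fails), alkene geometry and the remote C–Cl stereocentre.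

## Retrosynthetic reasoning

**13 ⇐ 12.** The C2′–OH and the 8‑OH are reconnected through a dimethylsilylene bridge (Si–C2′ and Si–O8, bonds that are not in the target). A direct O8–C2′ vinylogous ester was not chosen: its hydrolysis would either ionise the tertiary C8–O bond (acid) or enolise C5′ (base). Oxidative C–Si cleavage creates the C2′–O bond with retention, frees O8 in the same operation, and means the free 1,3‑dione enol is not handled before the last step.

**12 ⇐ 11.** Three bonds are cut, C1′–C2′, C3′–C4′ and C4′–C5′: a carbonylative [2+2+1] between the ethynylsilane and the distal C1′=C5′ bond of a chloroallene. All five ring‑D carbons arrive with their substituents in place. The tether fixes the regiochemistry (tethered alkyne carbon = C2′) and the alkene geometry, and the allene axis fixes C5′. The forward reaction has to choose the distal allene bond and leave the C–Cl bond intact.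

**11 ⇐ 9 ⇐ 8 ⇐ 7.** The silicon bridge is attached to the tertiary 8‑OH of 9. The chloroallene is cut at C5′–Cl: anti‑SN2′ substitution of the propargylic sulfonate 8 places chloride on the unhindered alkyne terminus and converts the C11 carbinol centre of 7 into the allene axis. C11 is thus the place where the stereochemical information for C5′ is stored, and it is erased when C11 becomes sp2.

**7 ⇐ 6 ⇐ 5.** Because the decalin offers no reliable bias at C11, the carbinol is set by a reagent‑controlled reduction of ynone 6; 5 can therefore be carried as an epimer mixture.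

**5 ⇐ 4 ⇐ 3 ⇐ 2.** The alkyne C1′≡C5′ is cut at the triple bond: one‑carbon homologation of the lactol 4 turns the lactone carbonyl carbon into C1′, so all sixteen carbons of the terpenoid are retained. The C11 oxygen comes from enolate oxidation of lactone 2.

**2 ⇐ 1.** The 8β‑O/9β‑C cis relationship is obtained by acid epimerisation of the commercial trans‑lactone 1 to the cis‑lactone 2, which supplies all four decalin stereocentres.

## Alternatives that were turned down

**Alternative 1:** (textbook) Cut C11=C1′ by aldol condensation and C5′–Cl by late electrophilic chlorination. The silyl‑protected aldehyde A1 would be condensed with the α′‑enolate of a commercial 3‑alkoxycyclopentenone, dehydrated and hydrolysed to the des‑chloro enol A2, which would then be chlorinated. Turned down because C5′ of A2 has no usable facial bias, so an epimer mixture is expected. In addition, C3′ between the two carbonyls is the most nucleophilic carbon and competes with C5′, the alkene geometry is left to the dehydration, and A1 is a β‑silyloxy aldehyde prone to β‑elimination and retro‑aldol cleavage. The step count is similar to the chosen route, but no stereochemical problem is solved.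

**Alternative 2:** (single‑atom deletion) Reconnect C4′ and C5′ through an extra carbon. The six‑membered chlorinated hydroxy‑quinone‑methide chromene A3 would be oxidised to the 1,2‑dione, ring‑contracted by benzilic acid rearrangement and decarboxylated to the oxygen‑bridged tetracycle A4; hydrolysis of the C2′–O8 bond would finish. Turned down because C5′ would arise from a late protonation of a fulvene‑type dienol, without control, and two acyl shifts are possible in the benzilic step. A3 itself needs an aryl–C11 coupling, a chromene closure with 8‑epi selectivity, a regioselective chlorination and redox adjustments, so the precursor costs more than the contraction wins. The final hydrolysis of a tertiary‑alkyl vinylogous ester would also ionise C8–O in acid or epimerise C5′ in base.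

**Alternative 3:** (polyene cyclisation) Cut C9–C10, C4–C5 and C8–O. A proton‑ or halonium‑initiated, catalyst‑controlled bicyclisation of the (2Z,6E)‑farnesyl chloro‑enedione A5, terminated by the enol oxygen, would give the pyran‑fused tricycle A6. Turned down because the 8β‑O configuration requires anti addition across a Z‑trisubstituted alkene, a case in which cation lifetimes erode stereospecificity at C8. The acidic chloro‑enedione is a weak, ambident terminator. A6 would still need dehydrogenation to install C11=C1′ and C2′=C3′ and ring opening of the pyran, and C5′ would again be uncontrolled.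

Key step: step 10

## Route

**Step 1**
Reactants: 1 (+)-sclareolide (trans‑fused γ‑lactone, 8α‑O)
Product: 2 8‑epi‑sclareolide, (3aS,5aS,9aS,9bR)-3a,6,6,9a‑tetramethyldecahydronaphtho[2,1‑b]furan‑2(1H)‑one (cis‑fused lactone; 8β‑O, 8α‑CH3, 9α‑H, 5α‑H, 10β‑CH3)
Conditions: conc. H2SO4, HCO2H, rt
Reagents that add atoms: none
Why: Acid ionises the tertiary C8–O bond (alkyl–oxygen cleavage) and the C8 cation is recaptured by the carboxyl group on the β face to give the thermodynamically preferred cis‑fused γ‑lactone; this inverts C8 to the 8S configuration of the target while C5, C9 and C10 are untouched.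

**Step 2**
Reactants: 2 8‑epi‑sclareolide
Product: 3 11‑hydroxy‑8‑epi‑sclareolide (α‑hydroxy lactone, both C11 epimers)
Conditions: KHMDS, THF, −78 °C; then 3‑phenyl‑2‑(phenylsulfonyl)oxaziridine, −78 °C; aq. NH4Cl
Reagents that add atoms: 3‑phenyl‑2‑(phenylsulfonyl)oxaziridine, O=S(=O)(N1OC1c1ccccc1)c1ccccc1
Why: Enolate hydroxylation of the lactone potassium enolate with an N‑sulfonyloxaziridine places oxygen on C11; the C11 configuration is of no consequence because C11 is oxidised to the ketone in step 5.

**Step 3**
Reactants: 3 11‑hydroxy‑8‑epi‑sclareolide
Product: 4 lactol of 3 (hemiacetal at C1′; mixture at C11 and C1′)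
Conditions: DIBAL‑H (2.5 equiv), CH2Cl2, −78 °C; Rochelle salt
Reagents that add atoms: none
Why: Partial reduction of a lactone to the lactol at low temperature (the first equivalent of hydride is consumed by the free hydroxyl); the lactol is the masked C1′ aldehyde.

**Step 4**
Reactants: 4 lactol
Product: 5 decalin as in 2 with free axial 8β‑OH and a 9β‑CH(OH)–C≡CH side chain (C11 epimers)
Conditions: dimethyl (1‑diazo‑2‑oxopropyl)phosphonate, K2CO3, MeOH, 0 °C → rt
Reagents that add atoms: dimethyl (1‑diazo‑2‑oxopropyl)phosphonate (Ohira–Bestmann reagent), COP(=O)(OC)C(=[N+]=[N-])C(C)=O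
Why: Seyferth–Gilbert homologation of the open aldehyde form of the lactol (alkylidene carbene, 1,2‑H shift) gives the terminal alkyne; it adds C5′, releases the 8β‑OH and turns the former lactone carbonyl carbon into C1′.

**Step 5**
Reactants: 5 propargylic diol
Product: 6 ynone, 9β‑C(=O)–C≡CH with free 8β‑OH
Conditions: Dess–Martin periodinane, pyridine, CH2Cl2, 0 °C → rt
Reagents that add atoms: none
Why: Dess–Martin oxidation of the secondary propargylic alcohol; the tertiary 8‑OH cannot be oxidised, and the near‑neutral medium avoids retro‑aldol cleavage and oxa‑Michael closure of the β‑hydroxy ynone.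

**Step 6**
Reactants: 6 ynone
Product: 7 (11S)‑propargylic alcohol, 9β‑[(S)‑CH(OH)–C≡CH], 8β‑OH
Conditions: (S)‑2‑methyl‑CBS‑oxazaborolidine (1 equiv), catecholborane, toluene, −78 °C
Reagents that add atoms: none
Why: Corey–Bakshi–Shibata reduction: with ethynyl as the small and the drimanyl group as the large substituent, the (S)‑oxazaborolidine should deliver hydride to give the (11S) carbinol under reagent control; catecholborane at −78 °C does not hydroborate the alkyne.

**Step 7**
Reactants: 7 (11S)‑propargylic alcohol
Product: 8 (11S)‑propargylic methanesulfonate, 8β‑OH free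
Conditions: MsCl, Et3N, CH2Cl2, −40 °C
Reagents that add atoms: methanesulfonyl chloride, CS(=O)(=O)Cl
Why: Selective sulfonylation of the secondary hydroxyl; the hindered tertiary 8‑OH does not react, and C11 keeps its configuration because no bond to C11 is broken.

**Step 8**
Reactants: 8 (11S)‑mesylate
Product: 9 (aR)‑[= (M)]‑1‑chloroallene, 9β‑CH=C=CHCl, 8β‑OH free
Conditions: CuCl, LiCl (LiCuCl2), THF, rt → 45 °C
Reagents that add atoms: lithium dichlorocuprate(I), made from CuCl and LiCl, [Li+].Cl[Cu-]Cl
Why: anti‑SN2′ substitution of a propargylic sulfonate by a chlorocuprate: chloride enters at the unhindered alkyne terminus C5′ anti to the leaving group, so the (11S) centre should be converted into the (aR) allene axis; direct SN2 at the neopentyl‑type C11 is blocked.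

**Step 9**
Reactants: 9 (aR)‑chloroallene
Product: 11 allenyne, 8β‑O–Si(CH3)2–C≡CH with the (aR)‑chloroallene on C9, via 8‑O‑chlorodimethylsilyl ether 10 (not isolated)
Conditions: Me2SiCl2 (5 equiv), Et3N, DMAP (cat.), CH2Cl2, 0 °C → rt; evaporate; HC≡CMgBr, THF, 0 °C
Reagents that add atoms: dichlorodimethylsilane, C[Si](C)(Cl)Cl; ethynylmagnesium bromide, C#C[Mg]Br
Why: Silylation of the tertiary alcohol with excess dichlorosilane gives the monochlorosilyl ether, and the Grignard reagent displaces the remaining Si–Cl; this installs the one‑atom silicon bridge between O8 and the future C2′ without touching the allene.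

**Step 10**
Reactants: 11 allenyne
Product: 12 tetracyclic (5′R)‑5′‑chloro dienone: cyclopentenone ring D fused to a seven‑membered oxasilacycle (O8–Si(CH3)2–C2′), C11=C1′ endocyclic in that ring
Conditions: [Rh(CO)2Cl]2 (10 mol %), CO (1 atm), toluene, 80–90 °C
Reagents that add atoms: carbon monoxide, [C-]#[O+]
Why: Proposed new method: an allenic Pauson–Khand reaction has not been run on a 1‑haloallene; the closest known reaction type is the Rh(I)‑catalysed carbonylative [2+2+1] of tethered allene‑ynes, which engages the distal allene double bond, accepts silicon‑containing tethers, forms bicyclo[5.3.0] dienones and passes the axial chirality of 1,3‑disubstituted allenes on to the new sp3 centre. Mechanism: Rh(I) binds the ethynylsilane and the distal C1′=C5′ π bond, oxidative cyclisation forms C1′–C2′ and a rhodacyclopentene with Rh on C3′ and C5′, CO inserts and reductive elimination closes C3′–C4′ and C4′–C5′. Ring D closes by this [2+2+1], and the seven‑membered ring O8–C8–C9–C11=C1′–C2′–Si closes in the same oxidative cyclisation as an annulation through the tether. For C5′, the lobes of the C1′=C5′ π bond lie in the plane of the C11 substituents, the tether can reach only the lobe on the C9 side and the addition across C1′=C5′ is suprafacial, so the (aR) axis should be translated into (5′R). C11=C1′ becomes a cis‑alkene inside the seven‑membered ring, which is the E geometry of the target (C9 syn to C2′). Ring‑D regiochemistry follows from connectivity: the tethered alkyne carbon becomes C2′ (β to the carbonyl, bearing Si) and the terminal alkyne CH becomes C3′. The step needs distal over proximal selectivity, secured by Rh(I) under CO and the four‑atom tether; an ene‑type cycloisomerisation is excluded because C5′ carries no allylic hydrogen; and the C–Cl bond must survive, which the electron‑poor carbonyl‑rhodium catalyst (a poor partner for oxidative addition to C(sp2)–Cl) makes plausible.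

**Step 11**
Reactants: 12 tetracyclic chloro dienone
Product: 13 the target, (4E,5R)-5‑chloro‑3‑hydroxy‑4‑{[(1R,2S,4aS,8aS)-2‑hydroxy‑2,5,5,8a‑tetramethyldecahydronaphthalen‑1‑yl]methylidene}cyclopent‑2‑en‑1‑one
Conditions: 30% H2O2, KF, KHCO3, THF/MeOH, 0 °C → rt; then acidify to pH ≈ 4
Reagents that add atoms: hydrogen peroxide, OO
Why: Tamao–Fleming oxidation of the alkoxy(alkenyl)dimethylsilane: hydroperoxide adds to fluoride‑activated silicon and C2′ migrates from Si to O with retention, which gives the C2′ enol (the vinylogous acid) and frees the 8β‑OH in one operation. The C11=C1′ geometry and C5′ are not involved, and the vinylogous acid is deprotonated by bicarbonate as it forms, which protects ring D from further attack.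

## Compound list

1 | (+)-sclareolide | CC1(C)CCC[C@]2(C)[C@@H](CC(=O)O3)[C@@]3(C)CC[C@@H]12 | starting material
2 | 8‑epi‑sclareolide | CC1(C)CCC[C@]2(C)[C@@H](CC(=O)O3)[C@]3(C)CC[C@@H]12 | intermediate
3 | 11‑hydroxy‑8‑epi‑sclareolide (C11 epimers) | CC1(C)CCC[C@]2(C)[C@@H](C(O)C(=O)O3)[C@]3(C)CC[C@@H]12 | intermediate
4 | lactol of 3 (epimers at C11 and C1′) | CC1(C)CCC[C@]2(C)[C@@H](C(O)C(O)O3)[C@]3(C)CC[C@@H]12 | intermediate
5 | 8β‑hydroxy 9β‑(1‑hydroxyprop‑2‑ynyl) decalin (C11 epimers) | CC1(C)CCC[C@]2(C)[C@@H](C(O)C#C)[C@@](C)(O)CC[C@@H]12 | intermediate
6 | ynone | CC1(C)CCC[C@]2(C)[C@@H](C(=O)C#C)[C@@](C)(O)CC[C@@H]12 | intermediate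
7 | (11S)‑propargylic alcohol | CC1(C)CCC[C@]2(C)[C@@H]([C@H](O)C#C)[C@@](C)(O)CC[C@@H]12 | intermediate
8 | (11S)‑propargylic mesylate | CC1(C)CCC[C@]2(C)[C@@H]([C@H](OS(C)(=O)=O)C#C)[C@@](C)(O)CC[C@@H]12 | intermediate
9 | (aR)‑chloroallene | CC1(C)CCC[C@]2(C)[C@@H](C([H])=[C@]=C([H])Cl)[C@@](C)(O)CC[C@@H]12 | intermediate
10 | 8‑O‑chlorodimethylsilyl ether of 9 | CC1(C)CCC[C@]2(C)[C@@H](C([H])=[C@]=C([H])Cl)[C@@](C)(O[Si](C)(C)Cl)CC[C@@H]12 | intermediate
11 | silicon‑tethered allenyne | CC1(C)CCC[C@]2(C)[C@@H](C([H])=[C@]=C([H])Cl)[C@@](C)(O[Si](C)(C)C#C)CC[C@@H]12 | intermediate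
12 | tetracyclic (5′R)‑chloro dienone siloxane | CC1(C)CCC[C@]2(C)[C@@H](C=C4[C@@H](Cl)C(=O)C=C4[Si](C)(C)O3)[C@]3(C)CC[C@@H]12 | intermediate
13 | CNP0279879.2 | CC1(C)CCC[C@]2(C)[C@@H](/C=C3\C(O)=CC(=O)[C@@H]3Cl)[C@@](C)(O)CC[C@@H]12 | target

## Step count and risk

Total step count: 11. Longest linear sequence: 11 steps (the route is linear from 1).

**Step 10 (key step, proposed new method).** The most likely failure is oxidative addition of Rh(I) into the allenyl C–Cl bond, or reversible metal‑mediated scrambling of the allene axis before cyclisation, which would cost the chloride or erode the C5′ configuration; oligomerisation of the terminal alkyne is a lesser risk. The fallback uses only known chemistry, sets out from mesylate 8 and returns at 12. SN2′ hydride transfer (LiAlH4, Et2O, 0 °C) would give the halogen‑free terminal allene F1, with 8β‑OH free and 9β‑CH=C=CH2. Tethering as in step 9 would give the allenyne F2. The Rh(I) allenic Pauson–Khand reaction, here on a substrate class for which it is established, would give the des‑chloro tetracycle F3. Kinetic enolisation toward C5′ (LiHMDS, THF, −78 °C) and chlorination with N‑chlorosuccinimide would then give 12 together with its C5′ epimer F4. These are diastereomers and would be separated by chromatography; F4 could be recycled by deprotonation and reprotonation. The price of this fallback is the loss of stereocontrol at C5′.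

**Step 11.** Nucleophilic epoxidation of the cross‑conjugated dienone, or enolisation toward C5′ under the basic fluoride/bicarbonate medium, may compete with attack of hydroperoxide at silicon. The fallback sets out from 12 and returns at 13 by a base‑free two‑stage sequence. HF·pyridine (THF, 0 °C) would open the Si–O8 bond to the alkenyl fluorosilane F8, with free 8β‑OH and C2′–Si(CH3)2F. An electrophilic oxidation (mCPBA, KHF2, DMF, rt) would then convert C2′–Si into C2′–OH.

**Step 8.** Partial loss of stereospecificity (cuprate‑mediated equilibration of the haloallene axis on long exposure) or sluggish substitution on this hindered substrate is possible. The fallback sets out from ynone 6 and returns at 9. Reduction with the (R)‑oxazaborolidine would give the (11R)‑propargylic alcohol F5. Thionyl chloride in Et2O (0 °C → rt) would convert F5 through its chlorosulfite by syn‑SNi′ delivery of chloride to C5′, which leads to the same (aR) axis. The same channel would use up any (11R) epimer if reagent control in step 6 were incomplete.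

**Step 4.** Base‑mediated isomerisation of the α‑hydroxy aldehyde form of the lactol (ene‑diol/α‑ketol shift) may compete with homologation. The fallback sets out from 3 and returns at 5. LiAlH4 would reduce 3 to the 8,11,1′‑triol F6, and NaIO4 would cleave it to the 8β‑hydroxy C11 aldehyde F7 (C1′ is lost in this variant). Ethynylmagnesium bromide (THF, −78 °C) would add to F7 to give 5, both alkyne carbons now coming from the Grignard reagent.

**Step 9.** Incomplete silylation of the axial tertiary 8β‑OH, which is syn‑diaxial to the C10 methyl, is the likely problem. The fallback sets out from 9 and returns at 11. Chloro(ethynyl)dimethylsilane F9 would be preformed from dichlorodimethylsilane and ethynylmagnesium bromide. Alcohol 9 would be deprotonated with LiHMDS (THF, −78 °C) and the lithium alkoxide quenched with F9, replacing amine‑assisted silylation by alkoxide silylation.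

## Further compounds

F1 | step 10 | terminal allene, 8β‑OH free, 9β‑CH=C=CH2 | CC1(C)CCC[C@]2(C)[C@@H](C=C=C)[C@@](C)(O)CC[C@@H]12
F2 | step 10 | silicon‑tethered halogen‑free allenyne | CC1(C)CCC[C@]2(C)[C@@H](C=C=C)[C@@](C)(O[Si](C)(C)C#C)CC[C@@H]12
F3 | step 10 | des‑chloro tetracyclic dienone siloxane | CC1(C)CCC[C@]2(C)[C@@H](C=C4CC(=O)C=C4[Si](C)(C)O3)[C@]3(C)CC[C@@H]12
F4 | step 10 | C5′ epimer of 12 | CC1(C)CCC[C@]2(C)[C@@H](C=C4[C@H](Cl)C(=O)C=C4[Si](C)(C)O3)[C@]3(C)CC[C@@H]12
F5 | step 8 | (11R)‑propargylic alcohol | CC1(C)CCC[C@]2(C)[C@@H]([C@@H](O)C#C)[C@@](C)(O)CC[C@@H]12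
F6 | step 4 | 8,11,1′‑triol (C11 epimers) | CC1(C)CCC[C@]2(C)[C@@H](C(O)CO)[C@@](C)(O)CC[C@@H]12
F7 | step 4 | 8β‑hydroxy C11 aldehyde | CC1(C)CCC[C@]2(C)[C@@H](C=O)[C@@](C)(O)CC[C@@H]12
F8 | step 11 | alkenyl fluorosilane with free 8β‑OH | CC1(C)CCC[C@]2(C)[C@@H](/C=C3\C([Si](C)(C)F)=CC(=O)[C@@H]3Cl)[C@@](C)(O)CC[C@@H]12
F9 | step 9 | chloro(ethynyl)dimethylsilane | C#C[Si](C)(C)Cl
A1 | alternative 1 | 8β‑triethylsilyloxy C11 aldehyde | CC1(C)CCC[C@]2(C)[C@@H](C=O)[C@@](C)(O[Si](CC)(CC)CC)CC[C@@H]12
A2 | alternative 1 | des‑chloro enol (alkene geometry not controlled) | CC1(C)CCC[C@]2(C)[C@@H](C=C3CC(=O)C=C3O)[C@@](C)(O)CC[C@@H]12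
A3 | alternative 2 | chlorinated hydroxy‑quinone‑methide chromene | CC1(C)CCC[C@]2(C)[C@@H](C=C4C(Cl)=C(O)C(=O)C=C4O3)[C@]3(C)CC[C@@H]12
A4 | alternative 2 | ring‑contracted oxygen‑bridged tetracycle (C5′ not controlled) | CC1(C)CCC[C@]2(C)[C@@H](C=C4C(Cl)C(=O)C=C4O3)[C@]3(C)CC[C@@H]12
A5 | alternative 3 | 4‑chloro‑5‑[(2Z,6E)‑farnesyl]cyclopent‑4‑ene‑1,3‑dione | CC(C)=CCC/C(C)=C/CC/C(C)=C\CC1=C(Cl)C(=O)CC1=O
A6 | alternative 3 | pyran‑fused cyclisation product (C5′ not controlled) | CC1(C)CCC[C@]2(C)[C@@H](CC4=C(O3)CC(=O)C4Cl)[C@]3(C)CC[C@@H]12
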